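**Retrosynthetic overview**
1. Target ⇒ one-flask double etherification of an epoxy diol: a bromonium ion on the prenyl olefin is trapped by the tertiary C7–OH (oxane ring, C10–Br), then the C1–C2 epoxide is opened transannularly by C8–OH (oxepane ring).
2. Epoxy diol ⇒ face-selective epoxidation of the ring olefin and allyl-to-prenyl cross-metathesis of an allyl diene diol.
3. Allyl diene diol ⇒ chelation-controlled allylation (C8) of an α-hydroxy aldehyde that already carries the cis C5 acetate.
4. α-Hydroxy aldehyde ⇒ cis-selective ketone reduction (C5) of a syn aldol adduct (C4, C7) made from a Birch-derived silyl dienol ether and 1,1-dimethoxypropan-2-one.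
5. Ring order: carbocycle (from 3-methylphenol) → oxirane → oxane → oxepane.

Convention and assumption: bisabolane numbering is used in the text (ring C1–C6, C1 bears the methyl, C4 bears the chain C7–C11; target = 1R,2R,4R,5S,7S,8S,10S), and in step 3 the (S,S)-ligand is assumed to give 7S as it does with pyruvate esters (otherwise its mirror image is used).

**Step 1**
Reactants: 1 3-methylphenol
Product: 2 tert-butyl(dimethyl)(3-methylphenoxy)silane
Conditions: TBSCl, imidazole, DMF, rt
Reagents that add atoms: tert-butyldimethylsilyl chloride, CC(C)(C)[Si](C)(C)Cl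
Why: Standard O-silylation of a phenol gives a bulky aryl silyl ether that survives dissolving-metal reduction and later serves as the enolsilane (no stereocentre).

**Step 2**
Reactants: 2 tert-butyl(dimethyl)(3-methylphenoxy)silane
Product: 3 tert-butyl(dimethyl)[(5-methylcyclohexa-1,4-dien-1-yl)oxy]silane
Conditions: Li, NH3(l), THF, t-BuOH, −78 °C; then NH4Cl
Reagents that add atoms: none
Why: Birch reduction of the aryl silyl ether leaves both donor substituents on double bonds, giving regiospecifically the skipped silyl dienol ether of the otherwise unstable 3-methylcyclohex-3-enone with the ring olefin already at C1=C2 (no stereocentre).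

**Step 3**
Reactants: 3 tert-butyl(dimethyl)[(5-methylcyclohexa-1,4-dien-1-yl)oxy]silane, 4 1,1-dimethoxypropan-2-one
Product: 5 (6S)-6-[(2S)-2-(tert-butyldimethylsilyloxy)-1,1-dimethoxypropan-2-yl]-3-methylcyclohex-3-en-1-one
Conditions: [Cu((S,S)-t-Bu-box)](SbF6)2 (10 mol %), CH2Cl2, −78 °C
Reagents that add atoms: none
Why: Proposed new method: ketone 4 should chelate divalent copper through its carbonyl and one methoxy oxygen just as pyruvate esters and (benzyloxy)acetaldehyde do in the known copper–bis(oxazoline) Mukaiyama aldol additions of enolsilanes (the closest known reaction type), so that enolsilane 3 attacks the unshielded carbonyl face (sets C7 by catalyst control) through an open antiperiplanar transition state that gives the syn C4/C7 relationship, and silyl transfer delivers the tertiary silyl ether, which also blocks retro-aldol cleavage.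

**Step 4**
Reactants: 5 (6S)-6-[(2S)-2-(tert-butyldimethylsilyloxy)-1,1-dimethoxypropan-2-yl]-3-methylcyclohex-3-en-1-one
Product: 7 (1S,6R)-6-[(2S)-2-(tert-butyldimethylsilyloxy)-1,1-dimethoxypropan-2-yl]-3-methylcyclohex-3-en-1-yl acetate, via lithium alkoxide 6 (not isolated)
Conditions: LiBH(s-Bu)3, THF, −78 °C; then Ac2O, DMAP, −78 °C → rt
Reagents that add atoms: acetic anhydride, CC(=O)OC(C)=O
Why: Substrate-controlled ketone reduction followed by O-acylation, in which the bulky trialkylborohydride attacks from the equatorial direction to give the axial C5 alkoxide cis to the equatorial side chain (sets C5), and this only free oxygen is acetylated in the same flask.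

**Step 5**
Reactants: 7 (1S,6R)-6-[(2S)-2-(tert-butyldimethylsilyloxy)-1,1-dimethoxypropan-2-yl]-3-methylcyclohex-3-en-1-yl acetate
Product: 8 (1S,6R)-6-[(2S)-2-hydroxy-1-oxopropan-2-yl]-3-methylcyclohex-3-en-1-yl acetate
Conditions: 48% aq. HF, MeCN, 0 °C → rt
Reagents that add atoms: water, O
Why: Aqueous HF cleaves the tertiary silyl ether and hydrolyses the dimethyl acetal in one operation (desilylation and acetal hydrolysis), while the acetate, the olefin and the non-epimerisable quaternary C7 are untouched.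

**Step 6**
Reactants: 8 (1S,6R)-6-[(2S)-2-hydroxy-1-oxopropan-2-yl]-3-methylcyclohex-3-en-1-yl acetate
Product: 9 (1S,6R)-6-[(2S,3S)-2,3-dihydroxyhex-5-en-2-yl]-3-methylcyclohex-3-en-1-yl acetate
Conditions: In powder, allyl bromide, THF/H2O (1:1), rt
Reagents that add atoms: allyl bromide, C=CCBr
Why: Barbier-type indium allylation that tolerates the acetate, in which the free tertiary α-hydroxyl and the aldehyde oxygen chelate indium (Cram-chelate model) so that the allyl group adds from the face flanked by the small C7 methyl and gives the 8S syn-diol.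

**Step 7**
Reactants: 9 (1S,6R)-6-[(2S,3S)-2,3-dihydroxyhex-5-en-2-yl]-3-methylcyclohex-3-en-1-yl acetate
Product: 10 (1S,3S,4R,6R)-4-[(2S,3S)-2,3-dihydroxyhex-5-en-2-yl]-1-methyl-7-oxabicyclo[4.1.0]heptan-3-yl acetate
Conditions: DMDO, acetone, −20 °C → 0 °C
Reagents that add atoms: dimethyldioxirane, CC1(C)OO1
Why: Neutral dioxirane epoxidation is selective for the electron-rich trisubstituted ring olefin over the monosubstituted allyl group and occurs anti to the axial C5 acetate of the half-chair (side chain equatorial), which sets the 1S,2R epoxide trans to acetate and side chain without acid that would trigger opening by the tertiary alcohol.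

**Step 8**
Reactants: 10 (1S,3S,4R,6R)-4-[(2S,3S)-2,3-dihydroxyhex-5-en-2-yl]-1-methyl-7-oxabicyclo[4.1.0]heptan-3-yl acetate
Product: 11 (1S,3S,4R,6R)-4-[(2S,3S)-2,3-dihydroxy-6-methylhept-5-en-2-yl]-1-methyl-7-oxabicyclo[4.1.0]heptan-3-yl acetate
Conditions: second-generation Grubbs catalyst (H2IMes)(PCy3)Cl2Ru=CHPh (5 mol %), 2-methylbut-2-ene/CH2Cl2, 35 °C
Reagents that add atoms: 2-methylbut-2-ene, CC=C(C)C
Why: Olefin cross-metathesis of the terminal allyl group with excess 2-methylbut-2-ene installs the prenyl olefin with loss of propene, and the trisubstituted epoxide, the free diol and the acetate are inert to the ruthenium carbene (no stereocentre touched).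

**Step 9**
Reactants: 11 (1S,3S,4R,6R)-4-[(2S,3S)-2,3-dihydroxy-6-methylhept-5-en-2-yl]-1-methyl-7-oxabicyclo[4.1.0]heptan-3-yl acetate
Product: 13 (1R,2R,4R,5S,7S,8S,10S)-5-acetoxy-10-bromo-1,8:7,11-diepoxybisabolan-2-ol (target CNP0247588.2), via bromo-oxane epoxide 12 (not isolated)
Conditions: TBCO, MeNO2, 4 Å MS, 0 °C; then CSA (10 mol %), 0 °C → rt
Reagents that add atoms: 2,4,4,6-tetrabromocyclohexa-2,5-dien-1-one (TBCO), O=C1C(Br)=CC(Br)(Br)C=C1Br
Why: Proposed new method: the bromonium ion on the only olefin is opened at tertiary C11 by the tertiary C7 hydroxyl through a chair transition state with equatorial bromine and equatorial carbocycle (Markovnikov 6-endo bromoetherification, sets C10), and the acid released by this ring closure (2,4,6-tribromophenol, reinforced by CSA) then activates the epoxide for attack of the remaining C8 hydroxyl at tertiary C1 with inversion through a boat carbocycle (sets C1 and unveils the trans C2 hydroxyl); closest known reaction types are TBCO bromoetherifications giving 3-bromo-2,2,6-trimethyloxanes and the acid-catalysed cyclisation of α-terpineol epoxide to hydroxycineole.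

**Compound list**
1 | 3-methylphenol | Cc1cccc(O)c1 | starting material
2 | tert-butyl(dimethyl)(3-methylphenoxy)silane | Cc1cccc(O[Si](C)(C)C(C)(C)C)c1 | intermediate
3 | tert-butyl(dimethyl)[(5-methylcyclohexa-1,4-dien-1-yl)oxy]silane | CC1=CCC=C(O[Si](C)(C)C(C)(C)C)C1 | intermediate
4 | 1,1-dimethoxypropan-2-one | CC(=O)C(OC)OC | starting material
5 | (6S)-6-[(2S)-2-(tert-butyldimethylsilyloxy)-1,1-dimethoxypropan-2-yl]-3-methylcyclohex-3-en-1-one | O=C1CC(C)=CC[C@H]1[C@](C)(O[Si](C)(C)C(C)(C)C)C(OC)OC | intermediate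
6 | lithium (1S,6R)-6-[(2S)-2-(tert-butyldimethylsilyloxy)-1,1-dimethoxypropan-2-yl]-3-methylcyclohex-3-en-1-olate | [Li+].[O-][C@H]1CC(C)=CC[C@H]1[C@](C)(O[Si](C)(C)C(C)(C)C)C(OC)OC | intermediate
7 | (1S,6R)-6-[(2S)-2-(tert-butyldimethylsilyloxy)-1,1-dimethoxypropan-2-yl]-3-methylcyclohex-3-en-1-yl acetate | CC(=O)O[C@H]1CC(C)=CC[C@H]1[C@](C)(O[Si](C)(C)C(C)(C)C)C(OC)OC | intermediate
8 | (1S,6R)-6-[(2S)-2-hydroxy-1-oxopropan-2-yl]-3-methylcyclohex-3-en-1-yl acetate | CC(=O)O[C@H]1CC(C)=CC[C@H]1[C@](C)(O)C=O | intermediate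
9 | (1S,6R)-6-[(2S,3S)-2,3-dihydroxyhex-5-en-2-yl]-3-methylcyclohex-3-en-1-yl acetate | CC(=O)O[C@H]1CC(C)=CC[C@H]1[C@](C)(O)[C@@H](O)CC=C | intermediate
10 | (1S,3S,4R,6R)-4-[(2S,3S)-2,3-dihydroxyhex-5-en-2-yl]-1-methyl-7-oxabicyclo[4.1.0]heptan-3-yl acetate | CC(=O)O[C@H]1C[C@]2(C)O[C@@H]2C[C@H]1[C@](C)(O)[C@@H](O)CC=C | intermediate
11 | (1S,3S,4R,6R)-4-[(2S,3S)-2,3-dihydroxy-6-methylhept-5-en-2-yl]-1-methyl-7-oxabicyclo[4.1.0]heptan-3-yl acetate | CC(=O)O[C@H]1C[C@]2(C)O[C@@H]2C[C@H]1[C@](C)(O)[C@@H](O)CC=C(C)C | intermediate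
12 | (1S,3S,4R,6R)-4-[(2S,3S,5S)-5-bromo-3-hydroxy-2,6,6-trimethyloxan-2-yl]-1-methyl-7-oxabicyclo[4.1.0]heptan-3-yl acetate | CC(=O)O[C@H]1C[C@]2(C)O[C@@H]2C[C@H]1[C@]3(C)OC(C)(C)[C@@H](Br)C[C@@H]3O | intermediate
13 | (1R,2R,4R,5S,7S,8S,10S)-5-acetoxy-10-bromo-1,8:7,11-diepoxybisabolan-2-ol | CC(=O)O[C@H]1C[C@@]2(C)O[C@H]3C[C@H](Br)C(C)(C)O[C@@]3(C)[C@@H]1C[C@H]2O | target

**Totals**
Total step count: 9. Longest linear sequence: 9 steps (1 → 13).

**Steps most likely to fail, with fallbacks**

Step 9 (the one-flask double etherification). The C8 hydroxyl can trap the bromonium ion in a 5-endo mode to give a bromo-oxolane. The tertiary C7 hydroxyl can open the epoxide before bromination and give a cineole-type bridged ether. The C5 acetate can participate at C1. The fallback sets out from 11 and returns at 13. The secondary C8 hydroxyl of 11 is silylated (Et3SiCl, imidazole) to the C8 triethylsilyl ether F1, so that only the tertiary C7 hydroxyl can trap the bromonium ion. TBCO in MeNO2 then gives the silylated bromo-oxane epoxide F2. HF·pyridine finally removes the silyl group, and the freed C8 hydroxyl opens the epoxide under the same acidic conditions to give 13.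

Step 3 (asymmetric aldol on an untested electrophile). Reactivity of the dialkoxy ketone, the sense and level of enantioselection, and silyl transfer to the hindered alkoxide are all unproven. The fallback sets out from 3 and returns at 8, and uses the established pyruvate version of the reaction.
- Enolsilane 3 and methyl pyruvate with [Cu((S,S)-t-Bu-box)](OTf)2 give the silylated syn keto ester F3.
- LiBH(s-Bu)3 reduces the ketone to the cis alkoxide, which closes onto the ester to give the cis-fused lactone F4.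
- Me2AlN(OMe)Me (from AlMe3 and MeNHOMe·HCl) opens the lactone to the hydroxy Weinreb amide F5.
- Ac2O/DMAP gives the acetoxy Weinreb amide F6.
- Cp2Zr(H)Cl reduces the amide, but not the acetate, to the silylated acetoxy aldehyde F7.
- Aqueous HF removes the silyl group to give 8.

Step 7 (ring epoxidation). The facial selectivity rests only on the axial acetate, and the product pairs a tertiary alcohol with an acid-labile epoxide through two further operations. The fallback sets out from 9 and returns at 13, and reverses the order of the oxidation events. Cross-metathesis of 9 with 2-methylbut-2-ene first gives the prenyl diene diol F8. TBCO then closes the oxane on the side chain while the ring olefin is still present, giving the bromo-oxane cyclohexene F9. DMDO epoxidation of the one remaining olefin, followed by CSA in the same flask, closes the oxepane to 13. The epoxide then never coexists with a free tertiary hydroxyl, and the wrong-face epoxide, which cannot cyclise, is removed by chromatography.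

**Further compounds**
F1 | step 9 | (1S,3S,4R,6R)-4-[(2S,3S)-2-hydroxy-6-methyl-3-(triethylsilyloxy)hept-5-en-2-yl]-1-methyl-7-oxabicyclo[4.1.0]heptan-3-yl acetate | CC(=O)O[C@H]1C[C@]2(C)O[C@@H]2C[C@H]1[C@](C)(O)[C@@H](O[Si](CC)(CC)CC)CC=C(C)C
F2 | step 9 | (1S,3S,4R,6R)-4-[(2S,3S,5S)-5-bromo-2,6,6-trimethyl-3-(triethylsilyloxy)oxan-2-yl]-1-methyl-7-oxabicyclo[4.1.0]heptan-3-yl acetate | CC(=O)O[C@H]1C[C@]2(C)O[C@@H]2C[C@H]1[C@]3(C)OC(C)(C)[C@@H](Br)C[C@@H]3O[Si](CC)(CC)CC
F3 | step 3 | methyl (2S)-2-(tert-butyldimethylsilyloxy)-2-[(1S)-4-methyl-2-oxocyclohex-4-en-1-yl]propanoate | O=C1CC(C)=CC[C@H]1[C@](C)(O[Si](C)(C)C(C)(C)C)C(=O)OC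
F4 | step 3 | (3S,3aR,7aS)-3-(tert-butyldimethylsilyloxy)-3,6-dimethyl-3a,4,7,7a-tetrahydro-1-benzofuran-2(3H)-one | CC1=CC[C@@H]2[C@H](C1)OC(=O)[C@@]2(C)O[Si](C)(C)C(C)(C)C
F5 | step 3 | (2S)-2-(tert-butyldimethylsilyloxy)-2-[(1R,2S)-2-hydroxy-4-methylcyclohex-4-en-1-yl]-N-methoxy-N-methylpropanamide | O[C@H]1CC(C)=CC[C@H]1[C@](C)(O[Si](C)(C)C(C)(C)C)C(=O)N(C)OC
F6 | step 3 | (1S,6R)-6-[(2S)-2-(tert-butyldimethylsilyloxy)-1-[methoxy(methyl)amino]-1-oxopropan-2-yl]-3-methylcyclohex-3-en-1-yl acetate | CC(=O)O[C@H]1CC(C)=CC[C@H]1[C@](C)(O[Si](C)(C)C(C)(C)C)C(=O)N(C)OC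
F7 | step 3 | (1S,6R)-6-[(2S)-2-(tert-butyldimethylsilyloxy)-1-oxopropan-2-yl]-3-methylcyclohex-3-en-1-yl acetate | CC(=O)O[C@H]1CC(C)=CC[C@H]1[C@](C)(O[Si](C)(C)C(C)(C)C)C=O
F8 | step 7 | (1S,6R)-6-[(2S,3S)-2,3-dihydroxy-6-methylhept-5-en-2-yl]-3-methylcyclohex-3-en-1-yl acetate | CC(=O)O[C@H]1CC(C)=CC[C@H]1[C@](C)(O)[C@@H](O)CC=C(C)C
F9 | step 7 | (1S,6R)-6-[(2S,3S,5S)-5-bromo-3-hydroxy-2,6,6-trimethyloxan-2-yl]-3-methylcyclohex-3-en-1-yl acetate | CC(=O)O[C@H]1CC(C)=CC[C@H]1[C@]2(C)OC(C)(C)[C@@H](Br)C[C@@H]2O
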